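(The numbers in the tables are calculated from invented constants; noise was put on by code.)

Slowness is the first question for this flask: does it reach its end within 8.0 min, and what stands there?

- ochre: starting material 15 mM; partner 25 mM; free catalyst 5 µM; run made earlier
- flask: starting material 10 mM; partner 25.0 mM; free catalyst 5.0 µM; time 8.0 min

ochre run (percent of the starting material charged)

| time / s | target / % | over-reaction product / % |
|---|---|---|
| 10.0 | 3.8 | 1.6 |
| 20.0 | 4.6 | 6.3 |
| 30.0 | 5.1 | 11.8 |
| 50.0 | 4.0 | 21.3 |
| 80.0 | 5.3 | 36.2 |
| 90.0 | 4.1 | 40.9 |

(each reading ± 0.5 percentage points)

- the earlier runs were read with a standard deviation of 0.5 percentage points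

1. concentration of target at 8.0 min, in mM
2. concentration of over-reaction product at 8.0 min, in mM

1. Speed at the start: in the ochre run, target and over-reaction product together grew at 0.0742 mM s⁻¹, and this flask has the same charges of partner and free catalyst.

2. What slows it: the ochre run's starting material read about 55.0% of its charge by the last reading, while the late slope of over-reaction product read 0.951 of the early one, so we give starting material a factor of 1. The readings do not show partner, so we assume one partner per starting material and a rate proportional to partner (pseudo-first-order), with the drain time, partner charge over starting rate, 5.61 min.

3. The end: in this flask starting material is the limiting reagent, and we reckon that using it up takes 2.25 min unslowed or 2.87 min slowed, shorter than the run. In the ochre run the target read flat near 0.672 mM, so for this flask we expect target between zero and that, and over-reaction product from 9.33 mM to 10 mM.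

4. The forecast, at the low end of our target span, gives 0.02 mM and 9.9 mM: “the target should have decayed and nearly everything should be over-reaction product”.

5. The flask gives 0.557 mM of target and 9.44 mM of over-reaction product, with 0% of starting material left at 4.00 min.

    partner + free catalyst → catalyst intermediate A (k = 900 L mol⁻¹ s⁻¹)
    catalyst intermediate A ⇌ catalyst intermediate B (K = 0.700, k = 2300 s⁻¹)
    starting material + catalyst intermediate B → catalyst intermediate C (k = 4.60 × 10⁵ L mol⁻¹ s⁻¹)
    catalyst intermediate C ⇌ free catalyst + target (K = 0.0150 M, k = 93.0 s⁻¹)
    free catalyst + target → free catalyst + over-reaction product (k = 25000 L mol⁻¹ s⁻¹)

The drain time puts this flask's partner at 86.7% of its charge at 0.800 min, and the flask holds 84.6%. The neighbour charged with 6.2 mM of partner has 0.620 equiv of partner to starting material, so partner is its smaller charge, and the same drain time gives 24.0% of that partner left at 8.0 min and 4.71 mM of over-reaction product. That neighbour holds less partner than reckoned, 12% of its charge unbound, with 5.40 mM of over-reaction product and 46% of its starting material still there, unbound.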